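## Retrosynthetic overview
1. Target ⇒ its di-tert-butyl ester, so the last step is one buffered global ester cleavage and no other protecting group is carried.
2. Both rings ⇒ one hydrogen-atom-initiated cycloisomerization of an acyclic C20 tetraene diester. H• adds to the acrylate CH2 (giving the C18 methyl and a C4 radical), C4–C5 closes ring A, C10–C9 closes ring B, and H• loss from C17 gives the 8(17)-methylene. This is the radical counterpart of the protonation/bicyclization/deprotonation that turns geranylgeranyl diphosphate into copalyl diphosphate.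
3. Only the C2 carbinol centre is preset. Held equatorial in the chair–chair fold, it relays to C4, C5, C9 and C10.
4. Tetraene ⇒ C16 β,γ-unsaturated aldehyde + tert-butyl 2-(bromomethyl)acrylate, joined at C2–C3 by an enantioselective chromium-catalysed allylation.
5. Aldehyde ⇒ (E)-geranylacetone by olefination, terminal allylic oxidation, methylenation, hydroboration/oxidation and alcohol oxidation.

Assumption: positions are given in labdane numbering (C19 = ring carboxyl on C4, OH on C2, C8=C17 exocyclic methylene, C15 = side-chain carboxyl). The SMILES reads as 2α-hydroxylabda-8(17),13E-diene-15,19-dioic acid of the normal series (C2 R, C4 S, C5 R, C9 S, C10 R), with the OH equatorial and C19 axial.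

## Route

Step 1
Reactants: 1 (E)-geranylacetone, (5E)-6,10-dimethylundeca-5,9-dien-2-one; 2 tert-butyl diethylphosphonoacetate
Product: 3 tert-butyl (2E,6E)-3,7,11-trimethyldodeca-2,6,10-trienoate (tert-butyl farnesoate)
Conditions: NaH, THF, 0 °C to rt; minor 2Z isomer removed on silica
Reagents that add atoms: tert-butyl diethylphosphonoacetate, CCOP(=O)(CC(=O)OC(C)(C)C)OCC
Why: Horner–Wadsworth–Emmons olefination of the methyl ketone gives mainly the favoured 2E trisubstituted enoate (the bulky ester raises the E preference), installs C14–C15 at the final oxidation level and leaves the 6E alkene untouched.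

Step 2
Reactants: 3 tert-butyl farnesoate
Product: 4 tert-butyl (2E,6E,10E)-3,7,11-trimethyl-12-oxododeca-2,6,10-trienoate
Conditions: SeO2 (1.1 equiv), 1,4-dioxane/H2O 20:1, 70 °C
Reagents that add atoms: selenium dioxide, O=[Se]=O
Why: Riley allylic oxidation (ene reaction, [2,3]-shift, then oxidation of the allylic alcohol) attacks the most electron-rich terminal isopropylidene and only its E-methyl group, which sets the 10E-enal geometry needed for the later C5=C10 alkene while the enoate stays inert.

Step 3
Reactants: 4 enal; 5 methyltriphenylphosphonium bromide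
Product: 6 tert-butyl (2E,6E,10E)-3,7,11-trimethyltrideca-2,6,10,12-tetraenoate
Conditions: Ph3PCH3Br, KOtBu, THF, 0 °C; then 4, 0 °C to rt
Reagents that add atoms: methyltriphenylphosphonium bromide, C[P+](c1ccccc1)(c1ccccc1)c1ccccc1.[Br-]
Why: Wittig methylenation with the non-stabilised ylide is fast and 1,2-selective on the enal and touches neither the hindered tert-butyl enoate nor any alkene geometry.

Step 4
Reactants: 6 tetraene ester
Product: 8 tert-butyl (2E,6E,10E)-13-hydroxy-3,7,11-trimethyltrideca-2,6,10-trienoate, via B-alkyl-9-BBN adduct 7 (not isolated)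
Conditions: 9-BBN (1.1 equiv), THF, 0 °C to rt; then 3 M NaOH, 30% H2O2, 0 °C
Reagents that add atoms: hydrogen peroxide, OO
Why: Brown hydroboration–oxidation works because 9-BBN adds anti-Markovnikov to the only monosubstituted alkene (the vinyl end of the diene) far faster than to trisubstituted or ester-conjugated alkenes, and alkaline peroxide then replaces boron by OH without harming the tert-butyl ester.

Step 5
Reactants: 8 homoallylic alcohol
Product: 9 tert-butyl (2E,6E,10E)-3,7,11-trimethyl-13-oxotrideca-2,6,10-trienoate
Conditions: IBX (1.5 equiv), DMSO, rt; used at once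
Reagents that add atoms: none
Why: Hypervalent-iodine (IBX) oxidation is neutral, stops at the aldehyde and avoids the amine bases that would pull the 10E β,γ-alkene into conjugation.

Step 6
Reactants: 9 β,γ-unsaturated aldehyde; 10 tert-butyl 2-(bromomethyl)acrylate
Product: 12 di-tert-butyl (2E,6E,10E,13R)-13-hydroxy-3,7,11-trimethyl-15-methylidenehexadeca-2,6,10-trienedioate, via trimethylsilyl ether 11 (not isolated)
Conditions: CrCl2 (10 mol %), 1,8-bis(4-isopropyl-4,5-dihydrooxazol-2-yl)-3,6-diphenylcarbazole (12 mol %, the antipode that directs attack to the Si face), iPr2NEt (30 mol %), Mn powder, TMSCl, THF, 0 °C; then 0.5 M aq citric acid/THF, 0 °C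
Reagents that add atoms: tert-butyl 2-(bromomethyl)acrylate, C=C(CBr)C(=O)OC(C)(C)C
Why: In this catalytic asymmetric Nozaki–Hiyama–Kishi-type 2-(alkoxycarbonyl)allylation, divalent chromium turns 10 into an allylchromium species that adds through a closed chair inside the tridentate ligand pocket to the Si face of 9, which sets C13 (labdane C2) as R, while the non-basic medium spares the labile aldehyde and the tert-butyl ester blocks lactonization.

Step 7
Reactants: 12 acyclic hydroxy tetraene diester
Product: 16 tert-butyl (1S,3R,4aR,5S,8aR)-5-[(3E)-5-tert-butoxy-3-methyl-5-oxopent-3-en-1-yl]-3-hydroxy-1,4a-dimethyl-6-methylidenedecahydronaphthalene-1-carboxylate, via acyclic C4 radical 13 (not isolated), via monocyclic C10 radical 14 (not isolated), via bicyclic C8 radical 15 (not isolated)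
Conditions: Co(dmgBF2)2(THF)2 (5 mol %), H2 (6 atm), degassed benzene (0.02 M), 50 °C, 48 h
Reagents that add atoms: none
Why: Proposed new method: the weak Co–H formed reversibly from the divalent cobalt complex and H2 gives H• only to the CH2 end of the α-substituted acrylate (the trisubstituted alkenes, the β,β-disubstituted enoate and the unactivated exocyclic alkene of the product accept H• orders of magnitude more slowly); the electrophilic tertiary radical 13 closes ring A 6-endo on the electron-rich C5=C10 alkene, radical 14 closes ring B 6-endo on C9=C8, the electron-poor C13=C14 enoate refuses the nucleophilic radical 15 so the cascade stops, and the bulky divalent cobalt complex takes H• back from the most accessible C17 methyl to give the 8(17)-alkene and regenerate Co–H; the all-chair fold keeps the C2 hydroxyl equatorial (axial OH would be syn-axial to C20 and C19), so the E-alkenes deliver the trans-decalin with C5 R, C10 R, C9 S and an equatorial side chain, and the fairly late transition state of the stabilised radical should put the flat ester axial and the larger methyl equatorial at C4 (S), as seen in manganese triacetate cyclizations of α-methyl β-keto esters; the closest known reaction types are the Co(dmgBF2)2L2/H2 hydrogen-atom-transfer cycloisomerization of α-substituted acrylate dienes and the radical polyene bicyclizations that end in an exocyclic alkene (Cp2TiCl, or Mn(OAc)3/Cu(OAc)2).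

Step 8
Reactants: 16 bicyclic di-tert-butyl ester
Product: 18 hypoxyterpoid A, (1S,3R,4aR,5S,8aR)-5-[(3E)-4-carboxy-3-methylbut-3-en-1-yl]-3-hydroxy-1,4a-dimethyl-6-methylidenedecahydronaphthalene-1-carboxylic acid, via tris(trimethylsilyl) derivative 17 (not isolated)
Conditions: TMSOTf (6 equiv), 2,6-lutidine (8 equiv), CH2Cl2, 0 °C to rt; then 10% aq citric acid/THF
Reagents that add atoms: none
Why: In this silyl-triflate tert-butyl ester cleavage, O-silylation of each carbonyl releases the tert-butyl group as isobutene, which needs no access to the hindered axial C19 carbonyl carbon, and the lutidine buffer leaves no free acid to isomerize the 8(17)-alkene or the 13E-enoate, after which the silyl esters and ether hydrolyse under mild acid with no stereocentre touched.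

## Compound list
1 | (E)-geranylacetone | CC(=O)CC/C=C(\C)CCC=C(C)C | starting material
2 | tert-butyl diethylphosphonoacetate | CCOP(=O)(CC(=O)OC(C)(C)C)OCC | starting material
3 | tert-butyl (2E,6E)-farnesoate | CC(C)=CCC/C(C)=C/CC/C(C)=C/C(=O)OC(C)(C)C | intermediate
4 | tert-butyl (2E,6E,10E)-3,7,11-trimethyl-12-oxododeca-2,6,10-trienoate | O=C/C(C)=C/CC/C(C)=C/CC/C(C)=C/C(=O)OC(C)(C)C | intermediate
5 | methyltriphenylphosphonium bromide | C[P+](c1ccccc1)(c1ccccc1)c1ccccc1.[Br-] | starting material
6 | tert-butyl (2E,6E,10E)-3,7,11-trimethyltrideca-2,6,10,12-tetraenoate | C=C/C(C)=C/CC/C(C)=C/CC/C(C)=C/C(=O)OC(C)(C)C | intermediate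
7 | B-alkyl-9-BBN adduct of 6 (boron on C13) | C1CC2CCCC(C1)B2CC/C(C)=C/CC/C(C)=C/CC/C(C)=C/C(=O)OC(C)(C)C | intermediate
8 | tert-butyl (2E,6E,10E)-13-hydroxy-3,7,11-trimethyltrideca-2,6,10-trienoate | OCC/C(C)=C/CC/C(C)=C/CC/C(C)=C/C(=O)OC(C)(C)C | intermediate
9 | tert-butyl (2E,6E,10E)-3,7,11-trimethyl-13-oxotrideca-2,6,10-trienoate | O=CC/C(C)=C/CC/C(C)=C/CC/C(C)=C/C(=O)OC(C)(C)C | intermediate
10 | tert-butyl 2-(bromomethyl)acrylate | C=C(CBr)C(=O)OC(C)(C)C | starting material
11 | (13R)-trimethylsilyl ether of 12 | C=C(C[C@H](O[Si](C)(C)C)C/C(C)=C/CC/C(C)=C/CC/C(C)=C/C(=O)OC(C)(C)C)C(=O)OC(C)(C)C | intermediate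
12 | di-tert-butyl (2E,6E,10E,13R)-13-hydroxy-3,7,11-trimethyl-15-methylidenehexadeca-2,6,10-trienedioate | C=C(C[C@H](O)C/C(C)=C/CC/C(C)=C/CC/C(C)=C/C(=O)OC(C)(C)C)C(=O)OC(C)(C)C | intermediate
13 | acyclic tertiary α-ester radical (labdane C4) | C[C](C[C@H](O)C/C(C)=C/CC/C(C)=C/CC/C(C)=C/C(=O)OC(C)(C)C)C(=O)OC(C)(C)C | intermediate
14 | monocyclic tertiary radical (ring A closed, radical at labdane C10) | CC(C)(C)OC(=O)/C=C(\C)CC/C=C(\C)CC[C@@H]1[C](C)C[C@@H](O)C[C@]1(C)C(=O)OC(C)(C)C | intermediate
15 | bicyclic tertiary radical (rings A and B closed, radical at labdane C8) | C[C]1CC[C@@H]2[C@](C)(C[C@@H](O)C[C@]2(C)C(=O)OC(C)(C)C)[C@H]1CC/C(C)=C/C(=O)OC(C)(C)C | intermediate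
16 | di-tert-butyl ester of hypoxyterpoid A | C=C1CC[C@@H]2[C@](C)(C[C@@H](O)C[C@]2(C)C(=O)OC(C)(C)C)[C@H]1CC/C(C)=C/C(=O)OC(C)(C)C | intermediate
17 | bis(trimethylsilyl) ester, 2-O-trimethylsilyl ether of hypoxyterpoid A | C=C1CC[C@@H]2[C@](C)(C[C@@H](O[Si](C)(C)C)C[C@]2(C)C(=O)O[Si](C)(C)C)[C@H]1CC/C(C)=C/C(=O)O[Si](C)(C)C | intermediate
18 | hypoxyterpoid A | C=C1CC[C@@H]2[C@](C)(C[C@@H](O)C[C@]2(C)C(=O)O)[C@H]1CC/C(C)=C/C(=O)O | target

## Step count and risks
Total step count: 8. Longest linear sequence: 8 (1 → 18).

**Step 7 is the most likely to fail.** The divalent cobalt complex may take H• back too early, which would isomerize the acrylate to the 2-methyl-2-enoate or give monocyclic dienes. The facial preference at C4 may also be only moderate, in which case the C4 epimer has to be removed by chromatography. The fallback separates radical generation from the Co–H equilibrium.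
- It sets out from 11, kept as the silyl ether by a non-acidic work-up of step 6.
- Chemoselective 1,4-hydrosilylation of the acrylate with [(Ph3P)CuH]6 (cat.) and PhMe2SiH in toluene gives the dimethylphenylsilyl ketene acetal F1.
- NBS in THF at −78 °C converts it into the tertiary α-bromo ester F2. Both C4 epimers form, which does not matter because that centre becomes the radical.
- Visible-light dual catalysis (fac-Ir(ppy)3 and Co(dmgH)2(py)Cl, iPr2NEt, MeCN) then runs a radical Heck-type bicyclization. The bromide is reduced to radical 13, and the base removes the cobalt hydride after the final H• abstraction. This gives the 2-O-trimethylsilyl ether of the bicyclic diester F3.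
- 1 M HCl/THF removes the silyl group, and the fallback comes back to the route at 16.

**Step 6 is the second risk.** Aldehyde 9 may enolize or slip into conjugation in the presence of TMSCl and metal salts, and the ee on this unbranched aldehyde is not guaranteed. The fallback replaces the reductive Barbier coupling with a preformed allylboron reagent that reacts through a closed six-membered transition state under chiral Brønsted acid catalysis.
- It sets out from 9 and 10.
- B2pin2, CuCl and KOAc in DMF convert 10 into tert-butyl 2-[(pinacolboryl)methyl]acrylate F4.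
- F4 adds to 9 in toluene at −30 °C with the BINOL-derived phosphoric acid TRIP (the antipode that directs attack to the Si face) to give the O-pinacolboryl adduct F5.
- Aqueous work-up hydrolyses F5, and the fallback comes back to the route at 12.

**Step 2 is the third risk.** Low yield, attack at the internal alkene and organoselenium residues are all possible. The fallback replaces C–H oxidation with degradation and re-olefination.
- It sets out from 3.
- NBS in THF/H2O at 0 °C gives, selectively at the terminal alkene, the racemic bromohydrin F6.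
- K2CO3 in MeOH closes it to the terminal epoxide F7.
- H5IO6 in THF/Et2O cleaves the epoxide to the trisnor aldehyde F8.
- 2-(Triphenylphosphoranylidene)propanal in warm toluene rebuilds the E-enal, and the fallback comes back to the route at 4.

## Further compounds
F1 | step 7 | dimethylphenylsilyl tert-butyl ketene acetal from 11 (E/Z mixture) | CC(C[C@H](O[Si](C)(C)C)C/C(C)=C/CC/C(C)=C/CC/C(C)=C/C(=O)OC(C)(C)C)=C(OC(C)(C)C)O[Si](C)(C)c1ccccc1
F2 | step 7 | di-tert-butyl (2E,6E,10E,13R)-15-bromo-3,7,11,15-tetramethyl-13-(trimethylsilyloxy)hexadeca-2,6,10-trienedioate (C15 epimers) | CC(Br)(C[C@H](O[Si](C)(C)C)C/C(C)=C/CC/C(C)=C/CC/C(C)=C/C(=O)OC(C)(C)C)C(=O)OC(C)(C)C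
F3 | step 7 | 2-O-trimethylsilyl ether of 16 | C=C1CC[C@@H]2[C@](C)(C[C@@H](O[Si](C)(C)C)C[C@]2(C)C(=O)OC(C)(C)C)[C@H]1CC/C(C)=C/C(=O)OC(C)(C)C
F4 | step 6 | tert-butyl 2-[(4,4,5,5-tetramethyl-1,3,2-dioxaborolan-2-yl)methyl]prop-2-enoate | C=C(CB1OC(C)(C)C(C)(C)O1)C(=O)OC(C)(C)C
F5 | step 6 | (13R)-O-pinacolboryl derivative of 12 | C=C(C[C@H](OB1OC(C)(C)C(C)(C)O1)C/C(C)=C/CC/C(C)=C/CC/C(C)=C/C(=O)OC(C)(C)C)C(=O)OC(C)(C)C
F6 | step 2 | tert-butyl (2E,6E)-10-bromo-11-hydroxy-3,7,11-trimethyldodeca-2,6-dienoate (racemic) | CC(C)(O)C(Br)CC/C(C)=C/CC/C(C)=C/C(=O)OC(C)(C)C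
F7 | step 2 | tert-butyl (2E,6E)-10,11-epoxy-3,7,11-trimethyldodeca-2,6-dienoate (racemic) | CC1(C)OC1CC/C(C)=C/CC/C(C)=C/C(=O)OC(C)(C)C
F8 | step 2 | tert-butyl (2E,6E)-3,7-dimethyl-10-oxodeca-2,6-dienoate | O=CCC/C(C)=C/CC/C(C)=C/C(=O)OC(C)(C)C
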